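## Retrosynthetic overview

1. Target 26 comes from macrocycle 25 by global desilylation; the ten-membered carbocycle is closed last by ring-closing metathesis at C9=C10 of ester 24.
2. Ester 24 comes from alcohol 23 and side-chain acid 20 by Mitsunobu esterification with inversion at C8; 23 comes from 22 by moving the lactone from O8 to O6.
3. 22 comes from the chromium-mediated allylation that joins bromobutenolide 15 (C7–C9, C11–C13) and aldehyde 9 (C1–C6, C10, C14, C15) at C6–C7, setting C6 and C7.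
4. 15 comes from crotonaldehyde, vinyl Grignard, kinetic resolution, 2-(bromomethyl)acrylic acid and RCM; 9 from 2-bromoallyl alcohol and methyl but-3-enoate (B-alkyl Suzuki), Wittig and asymmetric conjugate addition (C4); 20 from but-2-yne-1,4-diol.
5. Ring order: butenolide (step 10), then the γ-lactone re-closed on O6 (step 15), then the carbocycle (step 17).

Assumption: atoms are referred to by germacrane-type numbering (lactone O on C6, ester O on C8, C9=C10, C14 = CH2OH on C10, C15 = CH3 on C4, C11–C13 = methylene-lactone carbons); TBS = tert-butyldimethylsilyl, TES = triethylsilyl; (R,S)-Josiphos is taken to be the ligand antipode that gives the 3R adduct in step 5 (this assignment is from memory and should be checked; the mirror-image ligand gives 3S).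

## Route

**West fragment (aldehyde 9)**

Step 1
Reactants: 1 2-bromoprop-2-en-1-ol
Product: 2 [(2-bromoprop-2-en-1-yl)oxy](tert-butyl)dimethylsilane
Conditions: TBSCl, imidazole, CH2Cl2, 0 °C to rt
Reagents that add atoms: tert-butyldimethylsilyl chloride, CC(C)(C)[Si](C)(C)Cl
Why: Standard silylation of a primary allylic alcohol; the vinyl bromide is untouched.

Step 2
Reactants: 3 methyl but-3-enoate; 2 [(2-bromoprop-2-en-1-yl)oxy](tert-butyl)dimethylsilane
Product: 5 methyl 5-(TBSO-methyl)hex-5-enoate, via alkylborane 4 (not isolated)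
Conditions: 9-BBN, THF, 0 °C to rt; then 2, Pd(dppf)Cl2 (5 mol%), AsPh3, Cs2CO3, DMF/H2O, rt
Reagents that add atoms: none
Why: Anti-Markovnikov hydroboration of the terminal alkene followed by B-alkyl Suzuki–Miyaura sp3–sp2 coupling with the vinyl bromide builds the C1–C10 bond and the 1,1-disubstituted alkene.

Step 3
Reactants: 5 methyl 5-(TBSO-methyl)hex-5-enoate
Product: 6 5-(TBSO-methyl)hex-5-enal
Conditions: DIBAL-H (1.05 equiv), CH2Cl2, −78 °C; Rochelle salt
Reagents that add atoms: none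
Why: Partial reduction of the methyl ester stops at the aldehyde because the tetrahedral aluminium hemiacetal is stable at −78 °C.

Step 4
Reactants: 6 5-(TBSO-methyl)hex-5-enal
Product: 7 S-ethyl (2E)-7-(TBSO-methyl)octa-2,7-dienethioate
Conditions: Ph3P=CHC(O)SEt, CH2Cl2, 40 °C
Reagents that add atoms: S-ethyl (triphenylphosphoranylidene)thioacetate, CCSC(=O)C=P(c1ccccc1)(c1ccccc1)c1ccccc1
Why: Wittig olefination with a stabilised ylide gives the (E)-enethioate needed for the conjugate addition.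

Step 5
Reactants: 7 S-ethyl (2E)-7-(TBSO-methyl)octa-2,7-dienethioate
Product: 8 S-ethyl (3R)-3-methyl-7-(TBSO-methyl)oct-7-enethioate
Conditions: MeMgBr (1.2 equiv), CuBr·SMe2 (5 mol%), (R,S)-Josiphos (6 mol%), t-BuOMe, −75 °C
Reagents that add atoms: methylmagnesium bromide, C[Mg]Br
Why: Copper-catalysed asymmetric conjugate addition of the Grignard reagent to the (E)-thioenoate, in which the chiral ferrocenyl diphosphine–copper complex delivers methyl to one enantioface and sets C4 as R.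

Step 6
Reactants: 8 S-ethyl (3R)-3-methyl-7-(TBSO-methyl)oct-7-enethioate
Product: 9 (3R)-3-methyl-7-(TBSO-methyl)oct-7-enal
Conditions: DIBAL-H (1.1 equiv), CH2Cl2, −78 °C; Rochelle salt
Reagents that add atoms: none
Why: DIBAL-H reduction of a thioester stops cleanly at the aldehyde; the β-stereocentre is not epimerisable.

**East fragment (bromobutenolide 15)**

Step 7
Reactants: 10 (2E)-but-2-enal
Product: 11 rac-(4E)-hexa-1,4-dien-3-ol
Conditions: vinylmagnesium bromide, THF, −78 °C to 0 °C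
Reagents that add atoms: vinylmagnesium bromide, C=C[Mg]Br
Why: Grignard reagents add 1,2 to enals, giving the racemic bis-allylic alcohol.

Step 8
Reactants: 11 rac-(4E)-hexa-1,4-dien-3-ol
Product: 12 (3R,4E)-hexa-1,4-dien-3-ol
Conditions: Ti(OiPr)4 (0.2 equiv), L-(+)-DIPT (0.25 equiv), t-BuOOH (0.55 equiv), 4 Å sieves, CH2Cl2, −20 °C
Reagents that add atoms: none
Why: Sharpless kinetic resolution: with L-(+)-tartrate the 3S enantiomer is epoxidised quickly at its (E)-propenyl alkene, and the 3R alcohol (whose only matched alkene is the slow vinyl group) is recovered.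

Step 9
Reactants: 12 (3R,4E)-hexa-1,4-dien-3-ol; 13 2-(bromomethyl)prop-2-enoic acid
Product: 14 (3R,4E)-hexa-1,4-dien-3-yl 2-(bromomethyl)prop-2-enoate
Conditions: DCC, DMAP (5 mol%), CH2Cl2, 0 °C
Reagents that add atoms: none
Why: Steglich esterification at low temperature with little DMAP acylates the alcohol with retention and spares the allylic bromide.

Step 10
Reactants: 14 (3R,4E)-hexa-1,4-dien-3-yl 2-(bromomethyl)prop-2-enoate
Product: 15 (5S)-3-(bromomethyl)-5-[(1E)-prop-1-en-1-yl]furan-2(5H)-one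
Conditions: second-generation Grubbs catalyst (5 mol%), CH2Cl2, 40 °C, 5 mM
Reagents that add atoms: none
Why: Ring-closing metathesis between the fast-initiating vinyl group and the acrylate closes the butenolide with loss of ethene; the propenyl group is retained and the stereocentre is untouched (the descriptor changes from R to S only through CIP priorities).

**Side-chain acid 20**

Step 11
Reactants: 16 but-2-yne-1,4-diol
Product: 17 (2E)-2-(tributylstannyl)but-2-ene-1,4-diol
Conditions: Bu3SnH, PdCl2(PPh3)2 (2 mol%), THF, rt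
Reagents that add atoms: tributyltin hydride, CCCC[SnH](CCCC)CCCC
Why: Palladium-catalysed syn-hydrostannation of the symmetrical alkyne places tin trans to the C4 hydroxymethyl group, with no regiochemical issue.

Step 12
Reactants: 17 (2E)-2-(tributylstannyl)but-2-ene-1,4-diol
Product: 18 (2E)-1,4-bis(TBSO)-2-(tributylstannyl)but-2-ene
Conditions: TBSCl, imidazole, DMF, rt
Reagents that add atoms: tert-butyldimethylsilyl chloride, CC(C)(C)[Si](C)(C)Cl
Why: Double silylation of the two primary allylic alcohols.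

Step 13
Reactants: 18 (2E)-1,4-bis(TBSO)-2-(tributylstannyl)but-2-ene
Product: 20 (2E)-4-(TBSO)-2-(TBSO-methyl)but-2-enoic acid, via vinyllithium 19 (not isolated)
Conditions: n-BuLi, THF, −78 °C; CO2 gas, −78 °C to 0 °C; dilute HCl to pH 4
Reagents that add atoms: carbon dioxide, O=C=O
Why: Tin–lithium exchange and carboxylation both proceed with retention of alkene geometry, giving the (E)-acid with CO2H trans to C4; the silyl ether trans to lithium cannot undergo retro-Brook migration.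

**Fragment union and endgame**

Step 14
Reactants: 15 (5S)-3-(bromomethyl)-5-[(1E)-prop-1-en-1-yl]furan-2(5H)-one; 9 (3R)-3-methyl-7-(TBSO-methyl)oct-7-enal
Product: 22 (4S,5S)-4-[(1R,3R)-1-hydroxy-3-methyl-7-(TBSO-methyl)oct-7-en-1-yl]-3-methylidene-5-[(1E)-prop-1-en-1-yl]oxolan-2-one, via allylchromium dichloride 21 (not isolated)
Conditions: CrCl2 (4 equiv), THF, 0 °C to rt (15 in 1.3-fold excess)
Reagents that add atoms: none
Why: Nozaki–Hiyama allylation: the allylchromium adds through its γ-carbon (C7) in a chair Zimmerman–Traxler transition state, on the butenolide face anti to the propenyl group (4,5-trans), and because the ring locks the γ-substituent in the E-type position the carbinol is formed anti, which sets C7 (S) and C6 (R).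

Step 15
Reactants: 22 (4S,5S)-4-[(1R,3R)-1-hydroxy-3-methyl-7-(TBSO-methyl)oct-7-en-1-yl]-3-methylidene-5-[(1E)-prop-1-en-1-yl]oxolan-2-one
Product: 23 (4R,5R)-4-[(1S,2E)-1-hydroxybut-2-en-1-yl]-5-[(2R)-2-methyl-6-(TBSO-methyl)hept-6-en-1-yl]-3-methylideneoxolan-2-one
Conditions: DBU (0.2 equiv), toluene, 0 °C to rt; recovered 22 recycled
Reagents that add atoms: none
Why: Base-catalysed intramolecular transesterification (translactonisation) through a bicyclic orthoester-type alkoxide; the equilibrium is expected to favour acyl on the less acidic, non-allylic O6, and no stereocentre is touched (descriptors change only through CIP priorities).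

Step 16
Reactants: 23 (4R,5R)-4-[(1S,2E)-1-hydroxybut-2-en-1-yl]-5-[(2R)-2-methyl-6-(TBSO-methyl)hept-6-en-1-yl]-3-methylideneoxolan-2-one; 20 (2E)-4-(TBSO)-2-(TBSO-methyl)but-2-enoic acid
Product: 24 (1R,2E)-1-{(2R,3S)-2-[(2R)-2-methyl-6-(TBSO-methyl)hept-6-en-1-yl]-4-methylidene-5-oxooxolan-3-yl}but-2-en-1-yl (2E)-4-(TBSO)-2-(TBSO-methyl)but-2-enoate
Conditions: PPh3, DIAD, toluene, 0 °C to rt
Reagents that add atoms: none
Why: Mitsunobu esterification: SN2 displacement of the activated allylic oxyphosphonium by the carboxylate inverts C8 from S to R, the configuration of the target.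

Step 17
Reactants: 24 (1R,2E)-1-{(2R,3S)-2-[(2R)-2-methyl-6-(TBSO-methyl)hept-6-en-1-yl]-4-methylidene-5-oxooxolan-3-yl}but-2-en-1-yl (2E)-4-(TBSO)-2-(TBSO-methyl)but-2-enoate
Product: 25 (3aS,4R,5E,10R,11aR)-10-methyl-3-methylidene-2-oxo-6-(TBSO-methyl)-2,3,3a,4,7,8,9,10,11,11a-decahydrocyclodeca[b]furan-4-yl (2E)-4-(TBSO)-2-(TBSO-methyl)but-2-enoate
Conditions: second-generation Hoveyda–Grubbs catalyst (15 mol%), toluene, 80 °C, 1 mM
Reagents that add atoms: none
Why: Ring-closing metathesis between the propenyl group and the 1,1-disubstituted alkene (propene lost) closes the ten-membered ring as the ring-cis trisubstituted olefin (E by CIP because CH2OTBS outranks the ring CH2), which is strongly preferred over the strained ring-trans isomer; the conjugated exocyclic methylene and the side-chain acrylate are inert to the catalyst.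

Step 18
Reactants: 25 (3aS,4R,5E,10R,11aR)-10-methyl-3-methylidene-2-oxo-6-(TBSO-methyl)-2,3,3a,4,7,8,9,10,11,11a-decahydrocyclodeca[b]furan-4-yl (2E)-4-(TBSO)-2-(TBSO-methyl)but-2-enoate
Product: 26 (3aS,4R,5E,10R,11aR)-6-(hydroxymethyl)-10-methyl-3-methylidene-2-oxo-2,3,3a,4,7,8,9,10,11,11a-decahydrocyclodeca[b]furan-4-yl (2E)-4-hydroxy-2-(hydroxymethyl)but-2-enoate
Conditions: HF·pyridine, pyridine/THF, 0 °C to rt
Reagents that add atoms: none
Why: Buffered fluoride desilylation removes the three primary allylic silyl ethers without touching the α-methylene lactone, the allylic ester or any stereocentre; the free side-chain hydroxyls cannot lactonise because C4 is trans to the ester carbonyl.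

## Compound list

1 | 2-bromoprop-2-en-1-ol | OCC(Br)=C | starting material
2 | [(2-bromoprop-2-en-1-yl)oxy](tert-butyl)dimethylsilane | C=C(Br)CO[Si](C)(C)C(C)(C)C | intermediate
3 | methyl but-3-enoate | COC(=O)CC=C | starting material
4 | methyl 4-(9-borabicyclo[3.3.1]nonan-9-yl)butanoate | COC(=O)CCCB1C2CCCC1CCC2 | intermediate
5 | methyl 5-(TBSO-methyl)hex-5-enoate | COC(=O)CCCC(=C)CO[Si](C)(C)C(C)(C)C | intermediate
6 | 5-(TBSO-methyl)hex-5-enal | O=CCCCC(=C)CO[Si](C)(C)C(C)(C)C | intermediate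
7 | S-ethyl (2E)-7-(TBSO-methyl)octa-2,7-dienethioate | CCSC(=O)/C=C/CCCC(=C)CO[Si](C)(C)C(C)(C)C | intermediate
8 | S-ethyl (3R)-3-methyl-7-(TBSO-methyl)oct-7-enethioate | CCSC(=O)C[C@H](C)CCCC(=C)CO[Si](C)(C)C(C)(C)C | intermediate
9 | (3R)-3-methyl-7-(TBSO-methyl)oct-7-enal | O=CC[C@H](C)CCCC(=C)CO[Si](C)(C)C(C)(C)C | intermediate
10 | (2E)-but-2-enal | C/C=C/C=O | starting material
11 | rac-(4E)-hexa-1,4-dien-3-ol | C=CC(O)/C=C/C | intermediate
12 | (3R,4E)-hexa-1,4-dien-3-ol | C/C=C/[C@@H](C=C)O | intermediate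
13 | 2-(bromomethyl)prop-2-enoic acid | C=C(CBr)C(=O)O | starting material
14 | (3R,4E)-hexa-1,4-dien-3-yl 2-(bromomethyl)prop-2-enoate | C/C=C/[C@@H](C=C)OC(=O)C(=C)CBr | intermediate
15 | (5S)-3-(bromomethyl)-5-[(1E)-prop-1-en-1-yl]furan-2(5H)-one | C/C=C/[C@@H]1OC(=O)C(CBr)=C1 | intermediate
16 | but-2-yne-1,4-diol | OCC#CCO | starting material
17 | (2E)-2-(tributylstannyl)but-2-ene-1,4-diol | CCCC[Sn](CCCC)(CCCC)/C(CO)=C/CO | intermediate
18 | (2E)-1,4-bis(TBSO)-2-(tributylstannyl)but-2-ene | CCCC[Sn](CCCC)(CCCC)/C(CO[Si](C)(C)C(C)(C)C)=C/CO[Si](C)(C)C(C)(C)C | intermediate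
19 | (2Z)-1,4-bis(TBSO)but-2-en-2-yllithium | [Li]/C(CO[Si](C)(C)C(C)(C)C)=C/CO[Si](C)(C)C(C)(C)C | intermediate
20 | (2E)-4-(TBSO)-2-(TBSO-methyl)but-2-enoic acid | OC(=O)/C(CO[Si](C)(C)C(C)(C)C)=C/CO[Si](C)(C)C(C)(C)C | intermediate
21 | {[(5S)-2-oxo-5-[(1E)-prop-1-en-1-yl]-2,5-dihydrofuran-3-yl]methyl}chromium dichloride (trivalent chromium) | C/C=C/[C@@H]1OC(=O)C(C[Cr](Cl)Cl)=C1 | intermediate
22 | (4S,5S)-4-[(1R,3R)-1-hydroxy-3-methyl-7-(TBSO-methyl)oct-7-en-1-yl]-3-methylidene-5-[(1E)-prop-1-en-1-yl]oxolan-2-one | C=C1C(=O)O[C@@H](/C=C/C)[C@@H]1[C@H](O)C[C@H](C)CCCC(=C)CO[Si](C)(C)C(C)(C)C | intermediate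
23 | (4R,5R)-4-[(1S,2E)-1-hydroxybut-2-en-1-yl]-5-[(2R)-2-methyl-6-(TBSO-methyl)hept-6-en-1-yl]-3-methylideneoxolan-2-one | C=C1C(=O)O[C@H](C[C@H](C)CCCC(=C)CO[Si](C)(C)C(C)(C)C)[C@H]1[C@@H](O)/C=C/C | intermediate
24 | (1R,2E)-1-{(2R,3S)-2-[(2R)-2-methyl-6-(TBSO-methyl)hept-6-en-1-yl]-4-methylidene-5-oxooxolan-3-yl}but-2-en-1-yl (2E)-4-(TBSO)-2-(TBSO-methyl)but-2-enoate | C=C1C(=O)O[C@H](C[C@H](C)CCCC(=C)CO[Si](C)(C)C(C)(C)C)[C@H]1[C@H](OC(=O)/C(CO[Si](C)(C)C(C)(C)C)=C/CO[Si](C)(C)C(C)(C)C)/C=C/C | intermediate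
25 | (3aS,4R,5E,10R,11aR)-10-methyl-3-methylidene-2-oxo-6-(TBSO-methyl)-2,3,3a,4,7,8,9,10,11,11a-decahydrocyclodeca[b]furan-4-yl (2E)-4-(TBSO)-2-(TBSO-methyl)but-2-enoate | C=C1C(=O)O[C@@H]2C[C@H](C)CCC/C(CO[Si](C)(C)C(C)(C)C)=C\[C@@H](OC(=O)/C(CO[Si](C)(C)C(C)(C)C)=C/CO[Si](C)(C)C(C)(C)C)[C@@H]12 | intermediate
26 | (3aS,4R,5E,10R,11aR)-6-(hydroxymethyl)-10-methyl-3-methylidene-2-oxo-2,3,3a,4,7,8,9,10,11,11a-decahydrocyclodeca[b]furan-4-yl (2E)-4-hydroxy-2-(hydroxymethyl)but-2-enoate (CNP0131216.2) | C=C1C(=O)O[C@@H]2C[C@H](C)CCC/C(CO)=C\[C@@H](OC(=O)/C(=C/CO)CO)[C@@H]12 | target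

## Step count and risks

Total steps: 18 (West fragment 6, East fragment 4, side chain 3, union and endgame 5).
Longest linear sequence: 11 steps (steps 1–6, then 14–18).

Three steps most likely to fail:

**Step 15 (translactonisation).** The equilibrium may not favour 23, or the base may isomerise the exocyclic alkene into the ring. Fallback: build the lactone on O6 from the start. It sets out from 9: addition of vinylmagnesium bromide and Sharpless kinetic resolution of the C6 epimers (Ti(OiPr)4, L-(+)-DIPT, t-BuOOH) give (3R,5R)-5-methyl-9-(TBSO-methyl)deca-1,9-dien-3-ol F1. Steglich esterification with 13 gives (3R,5R)-5-methyl-9-(TBSO-methyl)deca-1,9-dien-3-yl 2-(bromomethyl)prop-2-enoate F2, and ring-closing metathesis with second-generation Grubbs catalyst gives (5R)-3-(bromomethyl)-5-[(2R)-2-methyl-6-(TBSO-methyl)hept-6-en-1-yl]furan-2(5H)-one F3. CrCl2-mediated allylation of crotonaldehyde 10 with this bromobutenolide forms C7–C8 anti to the C6 side chain and, through the chair transition state, the (1S)-carbinol; this is 23, where the route resumes.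

**Step 16 (Mitsunobu inversion at the hindered allylic C8).** SN2' attack, elimination or partial retention are possible. Fallback: invert C8 intramolecularly before the lactone is moved. It sets out from 22: TESOTf and 2,6-lutidine give (4R,5S)-4-[(1R,3R)-3-methyl-7-(TBSO-methyl)-1-(triethylsilyloxy)oct-7-en-1-yl]-3-methylidene-5-[(1E)-prop-1-en-1-yl]oxolan-2-one F4. LiOH in THF/H2O opens the lactone to (3R,4R,6R)-3-[(1S,2E)-1-hydroxybut-2-en-1-yl]-6-methyl-2-methylidene-10-(TBSO-methyl)-4-(triethylsilyloxy)undec-10-enoic acid F5. PPh3/DIAD lactonisation (5-exo SN2, inversion at C8) gives the cis-lactone (4R,5R)-4-[(1R,3R)-3-methyl-7-(TBSO-methyl)-1-(triethylsilyloxy)oct-7-en-1-yl]-3-methylidene-5-[(1E)-prop-1-en-1-yl]oxolan-2-one F6. PPTS in MeOH removes the TES group and catalytic DBU moves the acyl group to O6 (relief of the cis-lactone), giving (4R,5R)-4-[(1R,2E)-1-hydroxybut-2-en-1-yl]-5-[(2R)-2-methyl-6-(TBSO-methyl)hept-6-en-1-yl]-3-methylideneoxolan-2-one F7. Yamaguchi esterification with 20 (2,4,6-trichlorobenzoyl chloride, Et3N, DMAP; retention) then gives 24, where the route resumes.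

**Step 17 (ring-closing metathesis to the ten-membered ring).** Oligomerisation or failure to close on the acylated substrate is possible. Fallback: close the ring before acylation. It sets out from 23: metathesis of the free alcohol (second-generation Hoveyda–Grubbs catalyst, toluene, 80 °C, 1 mM) gives (3aR,4S,5E,10R,11aR)-4-hydroxy-10-methyl-3-methylidene-6-(TBSO-methyl)-3a,4,7,8,9,10,11,11a-octahydrocyclodeca[b]furan-2(3H)-one F8. Mitsunobu esterification of this macrocyclic alcohol with 20 (PPh3, DIAD; inversion at C8) gives 25, where the route resumes.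

## Further compounds

F1 | step 15 | (3R,5R)-5-methyl-9-(TBSO-methyl)deca-1,9-dien-3-ol | C=C[C@H](O)C[C@H](C)CCCC(=C)CO[Si](C)(C)C(C)(C)C
F2 | step 15 | (3R,5R)-5-methyl-9-(TBSO-methyl)deca-1,9-dien-3-yl 2-(bromomethyl)prop-2-enoate | C=C[C@H](OC(=O)C(=C)CBr)C[C@H](C)CCCC(=C)CO[Si](C)(C)C(C)(C)C
F3 | step 15 | (5R)-3-(bromomethyl)-5-[(2R)-2-methyl-6-(TBSO-methyl)hept-6-en-1-yl]furan-2(5H)-one | BrCC1=C[C@@H](C[C@H](C)CCCC(=C)CO[Si](C)(C)C(C)(C)C)OC1=O
F4 | step 16 | (4R,5S)-4-[(1R,3R)-3-methyl-7-(TBSO-methyl)-1-(triethylsilyloxy)oct-7-en-1-yl]-3-methylidene-5-[(1E)-prop-1-en-1-yl]oxolan-2-one | C=C1C(=O)O[C@@H](/C=C/C)[C@@H]1[C@H](O[Si](CC)(CC)CC)C[C@H](C)CCCC(=C)CO[Si](C)(C)C(C)(C)C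
F5 | step 16 | (3R,4R,6R)-3-[(1S,2E)-1-hydroxybut-2-en-1-yl]-6-methyl-2-methylidene-10-(TBSO-methyl)-4-(triethylsilyloxy)undec-10-enoic acid | C=C(C(=O)O)[C@H]([C@@H](O)/C=C/C)[C@H](O[Si](CC)(CC)CC)C[C@H](C)CCCC(=C)CO[Si](C)(C)C(C)(C)C
F6 | step 16 | (4R,5R)-4-[(1R,3R)-3-methyl-7-(TBSO-methyl)-1-(triethylsilyloxy)oct-7-en-1-yl]-3-methylidene-5-[(1E)-prop-1-en-1-yl]oxolan-2-one | C=C1C(=O)O[C@H](/C=C/C)[C@@H]1[C@H](O[Si](CC)(CC)CC)C[C@H](C)CCCC(=C)CO[Si](C)(C)C(C)(C)C
F7 | step 16 | (4R,5R)-4-[(1R,2E)-1-hydroxybut-2-en-1-yl]-5-[(2R)-2-methyl-6-(TBSO-methyl)hept-6-en-1-yl]-3-methylideneoxolan-2-one | C=C1C(=O)O[C@H](C[C@H](C)CCCC(=C)CO[Si](C)(C)C(C)(C)C)[C@H]1[C@H](O)/C=C/C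
F8 | step 17 | (3aR,4S,5E,10R,11aR)-4-hydroxy-10-methyl-3-methylidene-6-(TBSO-methyl)-3a,4,7,8,9,10,11,11a-octahydrocyclodeca[b]furan-2(3H)-one | C=C1C(=O)O[C@@H]2C[C@H](C)CCC/C(CO[Si](C)(C)C(C)(C)C)=C\[C@H](O)[C@@H]12
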